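**Retrosynthetic overview**
1. Target 11 ⇐ tricyclic lactone 10 by opening a temporary dihydrocoumarin ring; this lactone ties up the C5–OH and the CO2H, so only one phenol can close the chromanone.
2. 10 ⇐ o-tigloylphenol 9 by a catalyst-controlled, cis-selective intramolecular oxa-Michael addition (chromanone ring; sets C2 and C3 together).
3. 9 ⇐ 6 by iodination and neutral Stille prenylation; 6 ⇐ 4 by Friedel–Crafts tigloylation.
4. 4 ⇐ 5-methoxyresorcinol 1 + (E)-oct-2-enal 2 by enantioselective conjugate addition of the phloroglucinol nucleus with ring closure on the neighbouring phenol, then lactol oxidation (dihydrocoumarin ring; sets the side-chain centre).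
5. Ring order: dihydrocoumarin (temporary) first, chromanone last.

Assumption: quinidine is taken to give the 2S chromanone (quinine being the 2R-selective pseudo-enantiomer for this reaction type); if the first run shows the opposite sense, the alkaloid is swapped and nothing else changes.

**Step 1**
Reactants: 1 5-methoxyresorcinol (2 equiv); 2 (2E)-oct-2-enal
Product: 4 (4R)-7-hydroxy-5-methoxy-4-pentylchroman-2-one, via chromanol lactol 3 (not isolated)
Conditions: (S)-α,α-diphenylprolinol TMS ether (20 mol%), PhCO2H (20 mol%), toluene, 0 °C to rt; then Ag2CO3/Celite, toluene, 70 °C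
Reagents that add atoms: none
Why: Iminium-catalysed Friedel–Crafts conjugate addition/hemiacetalisation, in which the CPh2OTMS group of the (S)-catalyst shields one face of the (E)-iminium ion so the arene adds to the open face and gives the 4R centre; attack para to an OH (C4/C6 of 1) is expected to dominate over C2, and Fetizon oxidation of the lactol gives the lactone without touching that centre.

**Step 2**
Reactants: 4 (4R)-7-hydroxy-5-methoxy-4-pentylchroman-2-one; 5 tigloyl chloride
Product: 6 (4R)-7-hydroxy-5-methoxy-8-[(2E)-2-methylbut-2-enoyl]-4-pentylchroman-2-one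
Conditions: AlCl3 (3 equiv), CH2Cl2/PhNO2, 0 °C to rt; cold 1 M HCl work-up
Reagents that add atoms: none
Why: Friedel–Crafts C-acylation ortho to the phenol, expected at C8 because it is para to the OMe and gives an Al-chelated o-hydroxyaryl ketone, whereas C6 attack would twist the 5-OMe out of conjugation; the enone stays open because the phenol is held as the aluminium chelate and the work-up is cold and acidic.

**Step 3**
Reactants: 6 (4R)-7-hydroxy-5-methoxy-8-[(2E)-2-methylbut-2-enoyl]-4-pentylchroman-2-one
Product: 7 (4R)-7-hydroxy-6-iodo-5-methoxy-8-[(2E)-2-methylbut-2-enoyl]-4-pentylchroman-2-one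
Conditions: NIS (1.05 equiv), TFA (10 mol%), MeCN, 0 °C, dark
Reagents that add atoms: N-iodosuccinimide, O=C1CCC(=O)N1I
Why: Electrophilic aromatic iodination ortho to the phenol at the only remaining ring C–H; the electron-poor tigloyl alkene is inert to NIS.

**Step 4**
Reactants: 7 (4R)-7-hydroxy-6-iodo-5-methoxy-8-[(2E)-2-methylbut-2-enoyl]-4-pentylchroman-2-one; 8 tributyl(3-methylbut-2-en-1-yl)stannane (1.5 equiv)
Product: 9 (4R)-7-hydroxy-5-methoxy-8-[(2E)-2-methylbut-2-enoyl]-6-(3-methylbut-2-en-1-yl)-4-pentylchroman-2-one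
Conditions: Pd2(dba)3 (2.5 mol%), AsPh3 (20 mol%), degassed toluene, 80 °C; tin removed on KF/silica
Reagents that add atoms: none
Why: Stille coupling under neutral conditions, chosen because acid would cyclise the o-prenylphenol to a chroman and base would trigger a racemic oxa-Michael closure; reductive elimination at the less hindered allyl terminus gives the linear prenyl group.

**Step 5**
Reactants: 9 (4R)-7-hydroxy-5-methoxy-8-[(2E)-2-methylbut-2-enoyl]-6-(3-methylbut-2-en-1-yl)-4-pentylchroman-2-one
Product: 10 (4R,8S,9R)-5-methoxy-8,9-dimethyl-6-(3-methylbut-2-en-1-yl)-4-pentyl-3,4,8,9-tetrahydro-2H,10H-pyrano[2,3-f]chromene-2,10-dione (cis-8,9-dimethyl)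
Conditions: quinidine (20 mol%), 4 Å MS, PhCl, 15 °C, 3–5 d; chromatography on neutral silica
Reagents that add atoms: none
Why: Cinchona-alkaloid-catalysed 6-endo-trig intramolecular oxa-Michael addition, in which only the O7–H can reach the enone (the other ortho oxygen is the lactone), the alkaloid ion pair selects the enone face (2S in chromanone numbering) and the enol is protonated kinetically anti to the pseudo-axial C2 methyl to give the cis (3R) ketone; the remote 4R centre is untouched.

**Step 6**
Reactants: 10 (4R,8S,9R)-5-methoxy-8,9-dimethyl-6-(3-methylbut-2-en-1-yl)-4-pentyl-3,4,8,9-tetrahydro-2H,10H-pyrano[2,3-f]chromene-2,10-dione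
Product: 11 (3R)-3-[(2S,3R)-5-hydroxy-7-methoxy-2,3-dimethyl-8-(3-methylbut-2-en-1-yl)-4-oxochroman-6-yl]octanoic acid (target)
Conditions: LiOH·H2O (3 equiv), THF/H2O 3:1, 0 °C, 20 min; cold 1 M HCl to pH 3
Reagents that add atoms: lithium hydroxide, [Li+].[OH-]; water, O
Why: Saponification of an activated aryl lactone, which is much faster than ketone enolisation, and the phenoxide/carboxylate dianion formed is a vinylogous carboxylate that resists C3 deprotonation and retro-Michael opening; the cold acid quench gives the chelated 5-OH acid, which does not relactonise.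

**Compound list**
1 | 5-methoxybenzene-1,3-diol (5-methoxyresorcinol) | COc1cc(O)cc(O)c1 | starting material
2 | (2E)-oct-2-enal | CCCCC/C=C/C=O | starting material
3 | (4R)-5-methoxy-4-pentylchromane-2,7-diol (lactol, C2 anomers) | CCCCC[C@@H]1CC(O)Oc2cc(O)cc(OC)c21 | intermediate
4 | (4R)-7-hydroxy-5-methoxy-4-pentylchroman-2-one | CCCCC[C@@H]1CC(=O)Oc2cc(O)cc(OC)c21 | intermediate
5 | (2E)-2-methylbut-2-enoyl chloride (tigloyl chloride) | C/C=C(\C)C(=O)Cl | starting material
6 | (4R)-7-hydroxy-5-methoxy-8-[(2E)-2-methylbut-2-enoyl]-4-pentylchroman-2-one | CCCCC[C@@H]1CC(=O)Oc2c(C(=O)/C(C)=C/C)c(O)cc(OC)c21 | intermediate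
7 | (4R)-7-hydroxy-6-iodo-5-methoxy-8-[(2E)-2-methylbut-2-enoyl]-4-pentylchroman-2-one | CCCCC[C@@H]1CC(=O)Oc2c(C(=O)/C(C)=C/C)c(O)c(I)c(OC)c21 | intermediate
8 | tributyl(3-methylbut-2-en-1-yl)stannane | CCCC[Sn](CCCC)(CCCC)CC=C(C)C | starting material
9 | (4R)-7-hydroxy-5-methoxy-8-[(2E)-2-methylbut-2-enoyl]-6-(3-methylbut-2-en-1-yl)-4-pentylchroman-2-one | CCCCC[C@@H]1CC(=O)Oc2c(C(=O)/C(C)=C/C)c(O)c(CC=C(C)C)c(OC)c21 | intermediate
10 | (4R,8S,9R)-5-methoxy-8,9-dimethyl-6-(3-methylbut-2-en-1-yl)-4-pentyl-3,4,8,9-tetrahydro-2H,10H-pyrano[2,3-f]chromene-2,10-dione | CCCCC[C@@H]1CC(=O)Oc2c3C(=O)[C@H](C)[C@H](C)Oc3c(CC=C(C)C)c(OC)c21 | intermediate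
11 | (3R)-3-[(2S,3R)-5-hydroxy-7-methoxy-2,3-dimethyl-8-(3-methylbut-2-en-1-yl)-4-oxochroman-6-yl]octanoic acid | CCCCC[C@H](CC(=O)O)c1c(O)c2c(c(CC=C(C)C)c1OC)O[C@@H](C)[C@@H](C)C2=O | target

**Totals**
Total steps: 6. Longest linear sequence: 6 steps (1 → 11).

**Three steps most likely to fail**

Step 1 (regiochemistry on an unsymmetrical, triply activated phenol; double annulation; ee). The fallback sets out from 1 and returns at 4, making the ring first without stereochemistry and setting the centre afterwards by reduction. Pechmann condensation of 1 with commercial ethyl 3-oxooctanoate (MsOH or H2SO4, 0 °C to rt) gives the coumarin 7-hydroxy-5-methoxy-4-pentyl-2H-chromen-2-one F1, which is crystalline, so the minor 5-hydroxy-7-methoxy isomer is removed here. Copper hydride-catalysed enantioselective 1,4-reduction of its C3=C4 bond (Cu(OAc)2, DTBM-SEGPHOS, (EtO)2MeSiH, t-BuOH, toluene; ligand antipode chosen by HPLC comparison to give 4R; NH4F work-up frees the transiently silylated phenol) then delivers 4.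

Step 2 (C8 versus C6 acylation; survival of the open enone). The fallback sets out from 4 and returns at 9, reversing the order of the two electrophiles so that a C6 preference becomes useful. NBS (MeCN, 0 °C) puts the halogen on first to give (4R)-6-bromo-7-hydroxy-5-methoxy-4-pentylchroman-2-one F2, with the position confirmed by NOE. With C6 closed, 5/AlCl3 can acylate only C8, giving (4R)-6-bromo-7-hydroxy-5-methoxy-8-[(2E)-2-methylbut-2-enoyl]-4-pentylchroman-2-one F3; an aryl bromide tolerates AlCl3 better than the iodide would. Stille coupling of F3 with 8 (Pd2(dba)3, P(t-Bu)3, toluene, 90 °C) gives 9, bypassing 6 and 7.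

Step 5 (cis/trans ratio, ee, and slow attack of the alkaloid on the aryl lactone). The fallback sets out from 9 and returns at 10, separating the two stereochemical events. The ring is closed with a quinine- or quinidine-derived bifunctional squaramide (whichever pseudo-enantiomer gives the required 2S centre) chosen only for C2 control, and C3 is then allowed to settle with Et3N to the more stable trans ketone (4R,8S,9S)-5-methoxy-8,9-dimethyl-6-(3-methylbut-2-en-1-yl)-4-pentyl-3,4,8,9-tetrahydro-2H,10H-pyrano[2,3-f]chromene-2,10-dione F4. The ketone enolate is then formed (LiHMDS, THF, −78 °C, where ring opening of the cyclic enolate is slow) and protonated kinetically with 2,6-di-tert-butylphenol from the face anti to the C8 methyl, which gives the cis ketone 10.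

**Further compounds**
F1 | step 1 | 7-hydroxy-5-methoxy-4-pentyl-2H-chromen-2-one | CCCCCC1=CC(=O)Oc2cc(O)cc(OC)c12
F2 | step 2 | (4R)-6-bromo-7-hydroxy-5-methoxy-4-pentylchroman-2-one | CCCCC[C@@H]1CC(=O)Oc2cc(O)c(Br)c(OC)c21
F3 | step 2 | (4R)-6-bromo-7-hydroxy-5-methoxy-8-[(2E)-2-methylbut-2-enoyl]-4-pentylchroman-2-one | CCCCC[C@@H]1CC(=O)Oc2c(C(=O)/C(C)=C/C)c(O)c(Br)c(OC)c21
F4 | step 5 | (4R,8S,9S)-5-methoxy-8,9-dimethyl-6-(3-methylbut-2-en-1-yl)-4-pentyl-3,4,8,9-tetrahydro-2H,10H-pyrano[2,3-f]chromene-2,10-dione (trans) | CCCCC[C@@H]1CC(=O)Oc2c3C(=O)[C@@H](C)[C@H](C)Oc3c(CC=C(C)C)c(OC)c21
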